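**Retrosynthetic overview**
1. The target, 3-docosyl-2-hydroxy-5-methoxy-1,4-benzoquinone, comes from a 1,2,4-triacetoxyarene by deacetylation and oxidation, and that from an aryl methyl ketone by Baeyer–Villiger oxidation: the C2 hydroxyl is carried as an acetyl placeholder.
2. The aryl ketone comes from a [4+2] cycloaddition of 4-methoxy-2-(trimethylsilyloxy)furan with hexacos-3-yn-2-one and opening of the oxygen bridge. This forms C1–C2 and C3–C4 and closes the only ring, the six-membered carbocycle.
3. Feature: quinone atoms C1(=O)–C6(H)–C5(OMe)–C4(=O), with all three oxygens, are the C2–C3–C4–C5 unit of methyl tetronate (lactone C=O becomes C1=O, ring O becomes the C4 oxygen). Only C2 (OH) and C3 (docosyl) are missing, and they are the two alkyne carbons of the ynone.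
4. The furan comes from methyl tetronate by enolate O-silylation; the ynone from but-3-yn-2-ol and 1-bromodocosane by acetylide alkylation and oxidation.

Key step: step 4

Remark: the target has no stereocentre and no stereogenic double bond, so it is one achiral compound and no enantiocontrol is needed. But-3-yn-2-ol is used as the racemate because its carbinol centre is oxidised away in step 3.

**Step 1**
Reactants: 1 methyl tetronate (4-methoxyfuran-2(5H)-one)
Product: 3 4-methoxy-2-(trimethylsilyloxy)furan, via lithium 4-methoxyfuran-2-olate 2 (not isolated)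
Conditions: LDA (1.05 equiv), THF, −78 °C; TMSCl, −78 °C → rt; non-aqueous work-up (pentane, filtration), Kugelrohr distillation, used fresh
Reagents that add atoms: chlorotrimethylsilane, C[Si](C)(C)Cl
Why: LDA removes the C5 proton γ to the lactone carbonyl and the silyl chloride traps the dienolate on oxygen, so kinetic enolate O-silylation should give the aromatic 2-silyloxyfuran.

**Step 2**
Reactants: 4 but-3-yn-2-ol (racemic); 5 1-bromodocosane
Product: 7 rac-hexacos-3-yn-2-ol, via dilithiated but-3-yn-2-ol 6 (not isolated)
Conditions: n-BuLi (2.1 equiv), THF/HMPA, −78 → 0 °C; then 5, 0 °C → rt; H2O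
Reagents that add atoms: none
Why: In the alkoxide–acetylide dianion the carbon terminus is by far the better nucleophile toward a primary bromide, so SN2 acetylide alkylation should give the internal propargylic alcohol as the racemate.

**Step 3**
Reactants: 7 rac-hexacos-3-yn-2-ol
Product: 8 hexacos-3-yn-2-one
Conditions: Dess–Martin periodinane, CH2Cl2, rt
Reagents that add atoms: none
Why: Dess–Martin oxidation should convert the secondary propargylic alcohol into the conjugated ynone under neutral conditions that leave the alkyne and the chain untouched.

**Step 4**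
Reactants: 3 4-methoxy-2-(trimethylsilyloxy)furan; 8 hexacos-3-yn-2-one
Product: 11 1-(2-docosyl-3,6-dihydroxy-4-methoxyphenyl)ethan-1-one, via oxanorbornadiene cycloadduct 9 (not isolated), via aryl trimethylsilyl ether 10 (not isolated)
Conditions: 3 (1.5 equiv), toluene (concentrated), 80 °C, Ar, sealed tube; then 1 M HCl, THF, rt, under Ar
Reagents that add atoms: none
Why: The push–pull furan 3 is most nucleophilic at C5 (enol-ether β-carbon and vinylogous terminus of the silyl ketene acetal) and bonds there to the chain-bearing β-carbon of ynone 8 while furan C2 bonds to the acetyl-bearing α-carbon, in one asynchronous step or through a short-lived zwitterion that collapses; the closest known reaction type is the Diels–Alder reaction of 2-silyloxyfurans with acetylenic dienophiles followed by bridge opening to hydroquinone monosilyl ethers. The single carbocycle is closed in an intermolecular [4+2] mode that forms C1–C2 and C3–C4 of the later quinone. Adduct 9 is a bridged silyl ketal, so the C–O bridge bond at the silyloxy carbon should ionise, the bridgehead proton is lost and the ring aromatises to silyl ether 10, which dilute acid cleaves to 11. The two bridgehead stereocentres of 9 are transient and vanish on aromatisation, so no stereocontrol is needed. The step needs head-to-tail regiochemistry, which the matched polarisation secures (both donor groups of 3 direct to C5, the carbonyl of 8 directs to its β-carbon), and it needs ring closure to outrun conjugate addition with silyl transfer, which the thermal, Lewis-acid-free conditions favour.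

**Step 5**
Reactants: 11 1-(2-docosyl-3,6-dihydroxy-4-methoxyphenyl)ethan-1-one
Product: 12 2-acetyl-3-docosyl-5-methoxybenzene-1,4-diyl diacetate
Conditions: Ac2O, pyridine, DMAP (cat.), CH2Cl2, rt, Ar
Reagents that add atoms: acetic anhydride, CC(=O)OC(C)=O
Why: DMAP-catalysed acylation should cap both phenols, including the hydrogen-bonded one ortho to the ketone, which blocks oxidation of the hydroquinone to a quinone in the peracid step.

**Step 6**
Reactants: 12 2-acetyl-3-docosyl-5-methoxybenzene-1,4-diyl diacetate
Product: 13 3-docosyl-5-methoxybenzene-1,2,4-triyl triacetate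
Conditions: mCPBA, TFA (cat.), CH2Cl2, rt → 40 °C
Reagents that add atoms: 3-chloroperoxybenzoic acid, OOC(=O)c1cccc(Cl)c1
Why: In this Baeyer–Villiger oxidation the aryl group, which carries a para-methoxy donor, should migrate in preference to methyl, so oxygen is inserted between the ring and the acetyl carbon and the placeholder becomes an aryl acetate.

**Step 7**
Reactants: 13 3-docosyl-5-methoxybenzene-1,2,4-triyl triacetate
Product: 15 3-docosyl-2-hydroxy-5-methoxy-1,4-benzoquinone, via 3-docosyl-5-methoxybenzene-1,2,4-triol 14 (not isolated)
Conditions: HCl (1.25 M in MeOH), THF, 50 °C, Ar; evaporate; FeCl3 (2.2 equiv), THF/H2O, rt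
Reagents that add atoms: none
Why: Acid-catalysed transesterification should strip the three aryl acetates under argon, and iron(III) then oxidises the para-related hydroxyls at C1 and C4 of the triol to the quinone while the C2 hydroxyl remains, the classical end-game from 1,2,4-triacetoxyarenes to hydroxyquinones.

**Compound list**
1 | methyl tetronate (4-methoxyfuran-2(5H)-one) | COC1=CC(=O)OC1 | starting material
2 | lithium 4-methoxyfuran-2-olate | [Li+].COc1coc([O-])c1 | intermediate
3 | 4-methoxy-2-(trimethylsilyloxy)furan | COc1coc(O[Si](C)(C)C)c1 | intermediate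
4 | but-3-yn-2-ol (racemic) | CC(O)C#C | starting material
5 | 1-bromodocosane | CCCCCCCCCCCCCCCCCCCCCCBr | starting material
6 | dilithiated but-3-yn-2-ol (alkoxide–acetylide) | [Li+].[Li+].CC([O-])C#[C-] | intermediate
7 | rac-hexacos-3-yn-2-ol | CC(O)C#CCCCCCCCCCCCCCCCCCCCCCC | intermediate
8 | hexacos-3-yn-2-one | CC(=O)C#CCCCCCCCCCCCCCCCCCCCCCC | intermediate
9 | 1-[3-docosyl-5-methoxy-1-(trimethylsilyloxy)-7-oxabicyclo[2.2.1]hepta-2,5-dien-2-yl]ethan-1-one (racemic) | CC(=O)C1=C(CCCCCCCCCCCCCCCCCCCCCC)C2OC1(O[Si](C)(C)C)C=C2OC | intermediate
10 | 1-[2-docosyl-3-hydroxy-4-methoxy-6-(trimethylsilyloxy)phenyl]ethan-1-one | CC(=O)c1c(O[Si](C)(C)C)cc(OC)c(O)c1CCCCCCCCCCCCCCCCCCCCCC | intermediate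
11 | 1-(2-docosyl-3,6-dihydroxy-4-methoxyphenyl)ethan-1-one | CC(=O)c1c(O)cc(OC)c(O)c1CCCCCCCCCCCCCCCCCCCCCC | intermediate
12 | 2-acetyl-3-docosyl-5-methoxybenzene-1,4-diyl diacetate | CC(=O)c1c(OC(C)=O)cc(OC)c(OC(C)=O)c1CCCCCCCCCCCCCCCCCCCCCC | intermediate
13 | 3-docosyl-5-methoxybenzene-1,2,4-triyl triacetate | CC(=O)Oc1c(OC(C)=O)cc(OC)c(OC(C)=O)c1CCCCCCCCCCCCCCCCCCCCCC | intermediate
14 | 3-docosyl-5-methoxybenzene-1,2,4-triol | Oc1c(O)cc(OC)c(O)c1CCCCCCCCCCCCCCCCCCCCCC | intermediate
15 | 3-docosyl-2-hydroxy-5-methoxy-1,4-benzoquinone (3-docosyl-2-hydroxy-5-methoxycyclohexa-2,5-diene-1,4-dione) | CCCCCCCCCCCCCCCCCCCCCCC1=C(O)C(=O)C=C(OC)C1=O | target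

**Step count**
Total: 7 steps. Longest linear sequence: 6 steps (steps 2, 3, 4, 5, 6, 7 from but-3-yn-2-ol and 1-bromodocosane).

**Steps most likely to fail**

Step 4. The internal, singly activated alkyne may react slowly, so that the furan is lost by desilylation or by conjugate addition with silyl transfer that stops at an open-chain butenolide instead of closing the ring. The fallback gives up the cycloaddition and uses established arene chemistry; it sets out from 5 and comes back at 15. Commercial 1,2,4,5-tetramethoxybenzene is lithiated between two methoxy groups (n-BuLi, THF, 0 °C → rt) and alkylated with 5 (HMPA) to give 3-docosyl-1,2,4,5-tetramethoxybenzene F1. Ceric ammonium nitrate in MeCN/H2O/THF should demethylate it oxidatively to 3-docosyl-2,5-dimethoxy-1,4-benzoquinone F2. Perchloric acid (70 %) in dioxane at rt should then hydrolyse preferentially the methoxy group flanked by the alkyl chain, giving 15.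

Step 6. Peracid addition to the ketone, which is flanked on both sides, may be slow, and the diacetoxy-aryl ring has a weakened migratory drive, so that the ketone is returned or acetates are lost. The fallback is a Dakin oxidation of the unprotected ortho-hydroxy ketone; it sets out from 11 and comes back at 14. Treating 11 with 30 % H2O2 and aqueous NaOH in THF (EDTA, Ar, 0 °C → rt) should give, by phenoxide-driven aryl migration, 2-docosyl-3,6-dihydroxy-4-methoxyphenyl acetate F3. This is saponified in the same flask to triol 14, which after acidification enters the iron(III) stage of step 7.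

Step 2. Displacement on the waxy C22 bromide by the aggregated dianion may be sluggish, with competing elimination to docos-1-ene. The fallback separates chain attachment from the carbinol; it sets out from 5 and comes back at 8. Lithium acetylide–ethylenediamine complex in DMSO/THF at rt should convert 5 into tetracos-1-yne F4. Deprotonation (n-BuLi, THF, −78 °C) and acylation with N-methoxy-N-methylacetamide (Weinreb ketone synthesis) then give ynone 8 directly, so step 3 is not needed.

**Further compounds**
F1 | step 4 | 3-docosyl-1,2,4,5-tetramethoxybenzene | COc1cc(OC)c(OC)c(CCCCCCCCCCCCCCCCCCCCCC)c1OC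
F2 | step 4 | 3-docosyl-2,5-dimethoxycyclohexa-2,5-diene-1,4-dione | COC1=CC(=O)C(OC)=C(CCCCCCCCCCCCCCCCCCCCCC)C1=O
F3 | step 6 | 2-docosyl-3,6-dihydroxy-4-methoxyphenyl acetate | CC(=O)Oc1c(O)cc(OC)c(O)c1CCCCCCCCCCCCCCCCCCCCCC
F4 | step 2 | tetracos-1-yne | C#CCCCCCCCCCCCCCCCCCCCCCC
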